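**Retrosynthetic overview**
- Ring C (the pyranone) is closed last, by cyclodehydration of an o-hydroxyaryl 1,3-diketone; rings A and B are bought as benzenoids (5-methoxyresorcinol, methyl 2,4-dihydroxybenzoate).
- The diketone comes from the key intermolecular crossed Claisen condensation of the ring-A methyl ketone enolate with the ring-B methyl benzoate.
- The ring-A acetyl group is installed late by directed ortho-metalation of a 2-alkylresorcinol bis-MOM ether whose two ring CH positions are equivalent; the phenols are then re-dressed as allyl ethers, which come off without acid.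
- The (R) side-chain centre is set by Evans alkylation of a 3-arylpropanoyl (R)-benzyloxazolidinone with prenyl bromide; the imide C=O becomes the isopropenyl group (Weinreb amide, MeMgBr, Tebbe) and the prenyl group becomes the tertiary alcohol (Mukaiyama hydration).
- The 3-arylpropanoic acid comes from 5-methoxyresorcinol by MOM protection, ortho-lithiation/formylation, Knoevenagel–Doebner condensation and hydrogenation.

Assumption: the [C@H] centre of the SMILES is read as (R) (isopropenyl > CH2Ar > CH2CH2C(OH)Me2 > H); 5-methoxyresorcinol, (R)-4-benzyl-2-oxazolidinone, prenyl bromide and methyl 2,4-dihydroxybenzoate are taken as catalogue chemicals.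

**Route**

Step 1
Reactants: 1 5-methoxybenzene-1,3-diol (5-methoxyresorcinol)
Product: 2 1-methoxy-3,5-bis(methoxymethoxy)benzene
Conditions: MOMCl (2.6 eq), i-Pr2NEt, CH2Cl2, 0 °C → rt
Reagents that add atoms: chloromethyl methyl ether, COCCl
Why: Williamson-type O-alkylation of both phenols gives the bis-MOM ether, whose acetal oxygens later direct lithiation.

Step 2
Reactants: 2 1-methoxy-3,5-bis(methoxymethoxy)benzene
Product: 4 4-methoxy-2,6-bis(methoxymethoxy)benzaldehyde, via aryllithium 3 (not isolated)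
Conditions: n-BuLi, TMEDA, THF, 0 °C; then DMF, 0 °C → rt; aq NH4Cl
Reagents that add atoms: N,N-dimethylformamide, CN(C)C=O
Why: Directed ortho-metalation occurs at the position flanked by both OMOM groups (doubly chelated, most acidic) and the aryllithium is formylated by DMF.

Step 3
Reactants: 4 4-methoxy-2,6-bis(methoxymethoxy)benzaldehyde
Product: 5 (2E)-3-[4-methoxy-2,6-bis(methoxymethoxy)phenyl]prop-2-enoic acid
Conditions: CH2(CO2H)2 (3 eq), pyridine, piperidine (cat.), 90 °C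
Reagents that add atoms: malonic acid, OC(=O)CC(=O)O
Why: Knoevenagel–Doebner condensation with in situ decarboxylation gives the E-cinnamic acid under basic conditions that leave the MOM acetals intact.

Step 4
Reactants: 5 (2E)-3-[4-methoxy-2,6-bis(methoxymethoxy)phenyl]prop-2-enoic acid
Product: 6 3-[4-methoxy-2,6-bis(methoxymethoxy)phenyl]propanoic acid
Conditions: H2 (1 atm), 10% Pd/C, EtOAc, rt
Reagents that add atoms: none
Why: Heterogeneous catalytic hydrogenation saturates only the conjugated C=C bond.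

Step 5
Reactants: 6 3-[4-methoxy-2,6-bis(methoxymethoxy)phenyl]propanoic acid; 7 (4R)-4-benzyl-1,3-oxazolidin-2-one
Product: 9 (4R)-4-benzyl-3-{3-[4-methoxy-2,6-bis(methoxymethoxy)phenyl]propanoyl}-1,3-oxazolidin-2-one, via mixed pivalic anhydride 8 (not isolated)
Conditions: t-BuCOCl, Et3N, THF, −20 °C; then LiCl, 7, −20 °C → rt
Reagents that add atoms: none
Why: N-Acylation of the oxazolidinone through the mixed pivalic anhydride (LiCl/Et3N activation) is the standard mild entry to Evans imides.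

Step 6
Reactants: 9 (4R)-4-benzyl-3-{3-[4-methoxy-2,6-bis(methoxymethoxy)phenyl]propanoyl}-1,3-oxazolidin-2-one; 10 1-bromo-3-methylbut-2-ene (prenyl bromide)
Product: 12 (4R)-4-benzyl-3-[(2R)-2-{[4-methoxy-2,6-bis(methoxymethoxy)phenyl]methyl}-5-methylhex-4-enoyl]-1,3-oxazolidin-2-one, via sodium Z-enolate 11 (not isolated)
Conditions: NaN(SiMe3)2 (1.1 eq), THF, −78 °C; then 10 (3 eq), −78 → −40 °C
Reagents that add atoms: none
Why: In this Evans asymmetric alkylation the chelated Z-enolate is attacked by the allylic bromide on the face opposite the C4 benzyl group of the (R)-auxiliary, which sets the (2R) centre (dr typically ≥ 95:5, minor isomer removed by chromatography).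

Step 7
Reactants: 12 (4R)-4-benzyl-3-[(2R)-2-{[4-methoxy-2,6-bis(methoxymethoxy)phenyl]methyl}-5-methylhex-4-enoyl]-1,3-oxazolidin-2-one
Product: 13 (4R)-4-benzyl-3-[(2R)-5-hydroxy-2-{[4-methoxy-2,6-bis(methoxymethoxy)phenyl]methyl}-5-methylhexanoyl]-1,3-oxazolidin-2-one
Conditions: Co(acac)2 (20 mol %), PhSiH3, O2 (1 atm), THF, rt
Reagents that add atoms: dioxygen, O=O
Why: Mukaiyama hydration (Markovnikov hydrogen-atom transfer to the trisubstituted alkene, O2 trapping of the tertiary radical) gives the tertiary alcohol under neutral conditions that do not touch the imide or its α-centre.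

Step 8
Reactants: 13 (4R)-4-benzyl-3-[(2R)-5-hydroxy-2-{[4-methoxy-2,6-bis(methoxymethoxy)phenyl]methyl}-5-methylhexanoyl]-1,3-oxazolidin-2-one
Product: 14 (4R)-4-benzyl-3-[(2R)-2-{[4-methoxy-2,6-bis(methoxymethoxy)phenyl]methyl}-5-methyl-5-[(triethylsilyl)oxy]hexanoyl]-1,3-oxazolidin-2-one
Conditions: Et3SiCl, imidazole, DMAP (cat.), DMF, 40 °C
Reagents that add atoms: chlorotriethylsilane, CC[Si](Cl)(CC)CC
Why: Silyl ether formation masks the tertiary alcohol so that it cannot lactonise onto the activated acid or be acylated in the later Claisen step.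

Step 9
Reactants: 14 (4R)-4-benzyl-3-[(2R)-2-{[4-methoxy-2,6-bis(methoxymethoxy)phenyl]methyl}-5-methyl-5-[(triethylsilyl)oxy]hexanoyl]-1,3-oxazolidin-2-one
Product: 16 (2R)-2-{[4-methoxy-2,6-bis(methoxymethoxy)phenyl]methyl}-5-methyl-5-[(triethylsilyl)oxy]hexanoic acid, via lithium peroxycarboxylate 15 (not isolated)
Conditions: LiOH, H2O2, THF/H2O, 0 °C; then Na2SO3; then 1 M HCl to pH 4, 0 °C
Reagents that add atoms: hydrogen peroxide, OO
Why: Hydroperoxide-mediated hydrolysis cleaves the Evans imide selectively at the exocyclic carbonyl without epimerisation, and the auxiliary is recovered.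

Step 10
Reactants: 16 (2R)-2-{[4-methoxy-2,6-bis(methoxymethoxy)phenyl]methyl}-5-methyl-5-[(triethylsilyl)oxy]hexanoic acid
Product: 17 (2R)-N-methoxy-2-{[4-methoxy-2,6-bis(methoxymethoxy)phenyl]methyl}-N,5-dimethyl-5-[(triethylsilyl)oxy]hexanamide
Conditions: MeNH(OMe)·HCl, EDC·HCl, HOBt, N-methylmorpholine, CH2Cl2, 0 °C → rt
Reagents that add atoms: N,O-dimethylhydroxylamine hydrochloride, CNOC.Cl
Why: Carbodiimide/HOBt amide coupling gives the Weinreb amide, and an α-branched acid without an N-acyl group does not racemise under these conditions.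

Step 11
Reactants: 17 (2R)-N-methoxy-2-{[4-methoxy-2,6-bis(methoxymethoxy)phenyl]methyl}-N,5-dimethyl-5-[(triethylsilyl)oxy]hexanamide
Product: 18 (3R)-3-{[4-methoxy-2,6-bis(methoxymethoxy)phenyl]methyl}-6-methyl-6-[(triethylsilyl)oxy]heptan-2-one
Conditions: MeMgBr (3 eq), THF, 0 °C; aq NH4Cl
Reagents that add atoms: methylmagnesium bromide, C[Mg]Br
Why: In this Weinreb ketone synthesis the chelated tetrahedral intermediate survives until work-up, so there is neither over-addition nor enolisation of the α-centre.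

Step 12
Reactants: 18 (3R)-3-{[4-methoxy-2,6-bis(methoxymethoxy)phenyl]methyl}-6-methyl-6-[(triethylsilyl)oxy]heptan-2-one
Product: 19 5-methoxy-1,3-bis(methoxymethoxy)-2-{(2R)-5-methyl-2-(prop-1-en-2-yl)-5-[(triethylsilyl)oxy]hexyl}benzene
Conditions: Cp2Ti(μ-Cl)(μ-CH2)AlMe2 (Tebbe reagent, 1.5 eq), pyridine (cat.), THF/toluene, −40 → 0 °C; aq NaOH
Reagents that add atoms: Tebbe reagent Cp2Ti(μ-Cl)(μ-CH2)AlMe2, C[Al-]1(C)C[Ti]([Cl+]1)(C1C=CC=C1)C1C=CC=C1
Why: Tebbe methylenation uses a non-basic titanium methylidene, so the methyl ketone becomes the isopropenyl group without epimerising the adjacent stereocentre, which is thereafter no longer enolisable.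

Step 13
Reactants: 19 5-methoxy-1,3-bis(methoxymethoxy)-2-{(2R)-5-methyl-2-(prop-1-en-2-yl)-5-[(triethylsilyl)oxy]hexyl}benzene
Product: 21 1-[6-methoxy-2,4-bis(methoxymethoxy)-3-{(2R)-5-methyl-2-(prop-1-en-2-yl)-5-[(triethylsilyl)oxy]hexyl}phenyl]ethan-1-one, via aryllithium 20 (not isolated)
Conditions: n-BuLi (1.3 eq), TMEDA, THF, 0 °C; then MeC(O)N(OMe)Me, −78 → 0 °C; aq NH4Cl
Reagents that add atoms: N-methoxy-N-methylacetamide, CC(=O)N(C)OC
Why: Directed ortho-metalation between OMOM and OMe (the two ring CH positions are constitutionally equivalent) followed by Weinreb acylation gives a single acetophenone regioisomer.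

Step 14
Reactants: 21 1-[6-methoxy-2,4-bis(methoxymethoxy)-3-{(2R)-5-methyl-2-(prop-1-en-2-yl)-5-[(triethylsilyl)oxy]hexyl}phenyl]ethan-1-one
Product: 23 1-[2,4-dihydroxy-6-methoxy-3-{(2R)-5-methyl-2-(prop-1-en-2-yl)-5-[(triethylsilyl)oxy]hexyl}phenyl]ethan-1-one, via bis(triethylsilyl) aryl ether 22 (not isolated)
Conditions: Et3SiOTf (3 eq), 2,2′-bipyridyl (4.5 eq), MeCN, 0 °C → rt; then K2CO3 (0.2 eq), MeOH, rt
Reagents that add atoms: none
Why: Silyl triflate/2,2′-bipyridyl acetal exchange turns aryl MOM ethers into aryl silyl ethers without any Brønsted acid that could protonate the isopropenyl group, and carbonate-catalysed methanolysis then cleaves only the aryl O–Si bonds (the tertiary alkyl silyl ether stays).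

Step 15
Reactants: 23 1-[2,4-dihydroxy-6-methoxy-3-{(2R)-5-methyl-2-(prop-1-en-2-yl)-5-[(triethylsilyl)oxy]hexyl}phenyl]ethan-1-one
Product: 24 1-[2-hydroxy-6-methoxy-3-{(2R)-5-methyl-2-(prop-1-en-2-yl)-5-[(triethylsilyl)oxy]hexyl}-4-(prop-2-en-1-yloxy)phenyl]ethan-1-one
Conditions: allyl bromide (1.1 eq), K2CO3 (1.5 eq), acetone, 40 °C
Reagents that add atoms: allyl bromide, C=CCBr
Why: Williamson etherification is selective for the 4-OH because the 2-OH is hydrogen-bonded to the acetyl carbonyl and far less nucleophilic.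

Step 16
Reactants: 25 methyl 2,4-dihydroxybenzoate
Product: 26 methyl 2,4-bis(prop-2-en-1-yloxy)benzoate
Conditions: allyl bromide (2.5 eq), K2CO3 (3 eq), DMF, 60 °C
Reagents that add atoms: allyl bromide, C=CCBr
Why: Exhaustive Williamson etherification in DMF alkylates both phenols, including the ester-chelated 2-OH.

Step 17
Reactants: 24 1-[2-hydroxy-6-methoxy-3-{(2R)-5-methyl-2-(prop-1-en-2-yl)-5-[(triethylsilyl)oxy]hexyl}-4-(prop-2-en-1-yloxy)phenyl]ethan-1-one; 26 methyl 2,4-bis(prop-2-en-1-yloxy)benzoate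
Product: 27 1-[2,4-bis(prop-2-en-1-yloxy)phenyl]-3-[2-hydroxy-6-methoxy-3-{(2R)-5-methyl-2-(prop-1-en-2-yl)-5-[(triethylsilyl)oxy]hexyl}-4-(prop-2-en-1-yloxy)phenyl]propane-1,3-dione
Conditions: NaH (5 eq), THF, reflux; then 1 M HCl to pH 5, 0 °C
Reagents that add atoms: none
Why: This crossed Claisen condensation is the key fragment-joining C–C bond formation: the phenoxide/enolate dianion of the methyl ketone acylates on carbon with the non-enolisable benzoate and is driven forward by deprotonation of the 1,3-diketone.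

Step 18
Reactants: 27 1-[2,4-bis(prop-2-en-1-yloxy)phenyl]-3-[2-hydroxy-6-methoxy-3-{(2R)-5-methyl-2-(prop-1-en-2-yl)-5-[(triethylsilyl)oxy]hexyl}-4-(prop-2-en-1-yloxy)phenyl]propane-1,3-dione
Product: 28 2-[2,4-bis(prop-2-en-1-yloxy)phenyl]-5-methoxy-8-{(2R)-5-methyl-2-(prop-1-en-2-yl)-5-[(triethylsilyl)oxy]hexyl}-7-(prop-2-en-1-yloxy)-4H-chromen-4-one
Conditions: NaOAc, AcOH, 90 °C
Reagents that add atoms: none
Why: Cyclodehydration of the o-hydroxyaryl 1,3-diketone (second stage of a Baker–Venkataraman-type flavone synthesis) closes ring C through the only free phenol, in a buffered weak acid that does not protonate the isopropenyl group.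

Step 19
Reactants: 28 2-[2,4-bis(prop-2-en-1-yloxy)phenyl]-5-methoxy-8-{(2R)-5-methyl-2-(prop-1-en-2-yl)-5-[(triethylsilyl)oxy]hexyl}-7-(prop-2-en-1-yloxy)-4H-chromen-4-one
Product: 29 2-[2,4-bis(prop-2-en-1-yloxy)phenyl]-8-[(2R)-5-hydroxy-5-methyl-2-(prop-1-en-2-yl)hexyl]-5-methoxy-7-(prop-2-en-1-yloxy)-4H-chromen-4-one
Conditions: Bu4NF, THF, rt; aq NH4Cl
Reagents that add atoms: none
Why: Fluoride desilylation frees the tertiary alcohol under non-acidic conditions and also converges any material that lost the silyl group in step 18.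

Step 20
Reactants: 29 2-[2,4-bis(prop-2-en-1-yloxy)phenyl]-8-[(2R)-5-hydroxy-5-methyl-2-(prop-1-en-2-yl)hexyl]-5-methoxy-7-(prop-2-en-1-yloxy)-4H-chromen-4-one
Product: 30 2-(2,4-dihydroxyphenyl)-7-hydroxy-8-[(2R)-5-hydroxy-5-methyl-2-(prop-1-en-2-yl)hexyl]-5-methoxy-4H-chromen-4-one (CNP0256984.1)
Conditions: Pd(PPh3)4 (10 mol %), morpholine (10 eq), THF, rt
Reagents that add atoms: none
Why: Tsuji–Trost deallylation: zerovalent palladium ionises the three allyl aryl ethers and morpholine traps the π-allyl fragments, under neutral conditions that spare the isopropenyl group and the tertiary alcohol.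

**Compound list**
1 | 5-methoxybenzene-1,3-diol (5-methoxyresorcinol) | COc1cc(O)cc(O)c1 | starting material
2 | 1-methoxy-3,5-bis(methoxymethoxy)benzene | COCOc1cc(OC)cc(OCOC)c1 | intermediate
3 | [4-methoxy-2,6-bis(methoxymethoxy)phenyl]lithium | [Li]c1c(OCOC)cc(OC)cc1OCOC | intermediate
4 | 4-methoxy-2,6-bis(methoxymethoxy)benzaldehyde | COCOc1cc(OC)cc(OCOC)c1C=O | intermediate
5 | (2E)-3-[4-methoxy-2,6-bis(methoxymethoxy)phenyl]prop-2-enoic acid | COCOc1cc(OC)cc(OCOC)c1/C=C/C(=O)O | intermediate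
6 | 3-[4-methoxy-2,6-bis(methoxymethoxy)phenyl]propanoic acid | COCOc1cc(OC)cc(OCOC)c1CCC(=O)O | intermediate
7 | (4R)-4-benzyl-1,3-oxazolidin-2-one | O=C1N[C@H](Cc2ccccc2)CO1 | starting material
8 | 3-[4-methoxy-2,6-bis(methoxymethoxy)phenyl]propanoic 2,2-dimethylpropanoic anhydride | COCOc1cc(OC)cc(OCOC)c1CCC(=O)OC(=O)C(C)(C)C | intermediate
9 | (4R)-4-benzyl-3-{3-[4-methoxy-2,6-bis(methoxymethoxy)phenyl]propanoyl}-1,3-oxazolidin-2-one | COCOc1cc(OC)cc(OCOC)c1CCC(=O)N1[C@H](Cc2ccccc2)COC1=O | intermediate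
10 | 1-bromo-3-methylbut-2-ene (prenyl bromide) | CC(C)=CCBr | starting material
11 | sodium (Z)-enolate of 9 | [Na+].[O-]/C(=C\Cc1c(OCOC)cc(OC)cc1OCOC)N1[C@H](Cc2ccccc2)COC1=O | intermediate
12 | (4R)-4-benzyl-3-[(2R)-2-{[4-methoxy-2,6-bis(methoxymethoxy)phenyl]methyl}-5-methylhex-4-enoyl]-1,3-oxazolidin-2-one | O=C(N1[C@H](Cc2ccccc2)COC1=O)[C@H](CC=C(C)C)Cc1c(OCOC)cc(OC)cc1OCOC | intermediate
13 | (4R)-4-benzyl-3-[(2R)-5-hydroxy-2-{[4-methoxy-2,6-bis(methoxymethoxy)phenyl]methyl}-5-methylhexanoyl]-1,3-oxazolidin-2-one | O=C(N1[C@H](Cc2ccccc2)COC1=O)[C@H](CCC(C)(C)O)Cc1c(OCOC)cc(OC)cc1OCOC | intermediate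
14 | (4R)-4-benzyl-3-[(2R)-2-{[4-methoxy-2,6-bis(methoxymethoxy)phenyl]methyl}-5-methyl-5-[(triethylsilyl)oxy]hexanoyl]-1,3-oxazolidin-2-one | O=C(N1[C@H](Cc2ccccc2)COC1=O)[C@H](CCC(C)(C)O[Si](CC)(CC)CC)Cc1c(OCOC)cc(OC)cc1OCOC | intermediate
15 | lithium (2R)-2-{[4-methoxy-2,6-bis(methoxymethoxy)phenyl]methyl}-5-methyl-5-[(triethylsilyl)oxy]hexaneperoxoate | [Li+].[O-]OC(=O)[C@H](CCC(C)(C)O[Si](CC)(CC)CC)Cc1c(OCOC)cc(OC)cc1OCOC | intermediate
16 | (2R)-2-{[4-methoxy-2,6-bis(methoxymethoxy)phenyl]methyl}-5-methyl-5-[(triethylsilyl)oxy]hexanoic acid | OC(=O)[C@H](CCC(C)(C)O[Si](CC)(CC)CC)Cc1c(OCOC)cc(OC)cc1OCOC | intermediate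
17 | (2R)-N-methoxy-2-{[4-methoxy-2,6-bis(methoxymethoxy)phenyl]methyl}-N,5-dimethyl-5-[(triethylsilyl)oxy]hexanamide | CON(C)C(=O)[C@H](CCC(C)(C)O[Si](CC)(CC)CC)Cc1c(OCOC)cc(OC)cc1OCOC | intermediate
18 | (3R)-3-{[4-methoxy-2,6-bis(methoxymethoxy)phenyl]methyl}-6-methyl-6-[(triethylsilyl)oxy]heptan-2-one | CC(=O)[C@H](CCC(C)(C)O[Si](CC)(CC)CC)Cc1c(OCOC)cc(OC)cc1OCOC | intermediate
19 | 5-methoxy-1,3-bis(methoxymethoxy)-2-{(2R)-5-methyl-2-(prop-1-en-2-yl)-5-[(triethylsilyl)oxy]hexyl}benzene | C=C(C)[C@H](CCC(C)(C)O[Si](CC)(CC)CC)Cc1c(OCOC)cc(OC)cc1OCOC | intermediate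
20 | [6-methoxy-2,4-bis(methoxymethoxy)-3-{(2R)-5-methyl-2-(prop-1-en-2-yl)-5-[(triethylsilyl)oxy]hexyl}phenyl]lithium | C=C(C)[C@H](CCC(C)(C)O[Si](CC)(CC)CC)Cc1c(OCOC)cc(OC)c([Li])c1OCOC | intermediate
21 | 1-[6-methoxy-2,4-bis(methoxymethoxy)-3-{(2R)-5-methyl-2-(prop-1-en-2-yl)-5-[(triethylsilyl)oxy]hexyl}phenyl]ethan-1-one | C=C(C)[C@H](CCC(C)(C)O[Si](CC)(CC)CC)Cc1c(OCOC)cc(OC)c(C(C)=O)c1OCOC | intermediate
22 | 1-[6-methoxy-3-{(2R)-5-methyl-2-(prop-1-en-2-yl)-5-[(triethylsilyl)oxy]hexyl}-2,4-bis[(triethylsilyl)oxy]phenyl]ethan-1-one | C=C(C)[C@H](CCC(C)(C)O[Si](CC)(CC)CC)Cc1c(O[Si](CC)(CC)CC)cc(OC)c(C(C)=O)c1O[Si](CC)(CC)CC | intermediate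
23 | 1-[2,4-dihydroxy-6-methoxy-3-{(2R)-5-methyl-2-(prop-1-en-2-yl)-5-[(triethylsilyl)oxy]hexyl}phenyl]ethan-1-one | C=C(C)[C@H](CCC(C)(C)O[Si](CC)(CC)CC)Cc1c(O)cc(OC)c(C(C)=O)c1O | intermediate
24 | 1-[2-hydroxy-6-methoxy-3-{(2R)-5-methyl-2-(prop-1-en-2-yl)-5-[(triethylsilyl)oxy]hexyl}-4-(prop-2-en-1-yloxy)phenyl]ethan-1-one | C=C(C)[C@H](CCC(C)(C)O[Si](CC)(CC)CC)Cc1c(OCC=C)cc(OC)c(C(C)=O)c1O | intermediate
25 | methyl 2,4-dihydroxybenzoate | COC(=O)c1ccc(O)cc1O | starting material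
26 | methyl 2,4-bis(prop-2-en-1-yloxy)benzoate | COC(=O)c1ccc(OCC=C)cc1OCC=C | intermediate
27 | 1-[2,4-bis(prop-2-en-1-yloxy)phenyl]-3-[2-hydroxy-6-methoxy-3-{(2R)-5-methyl-2-(prop-1-en-2-yl)-5-[(triethylsilyl)oxy]hexyl}-4-(prop-2-en-1-yloxy)phenyl]propane-1,3-dione | C=C(C)[C@H](CCC(C)(C)O[Si](CC)(CC)CC)Cc1c(OCC=C)cc(OC)c(C(=O)CC(=O)c2ccc(OCC=C)cc2OCC=C)c1O | intermediate
28 | 2-[2,4-bis(prop-2-en-1-yloxy)phenyl]-5-methoxy-8-{(2R)-5-methyl-2-(prop-1-en-2-yl)-5-[(triethylsilyl)oxy]hexyl}-7-(prop-2-en-1-yloxy)-4H-chromen-4-one | C=C(C)[C@H](CCC(C)(C)O[Si](CC)(CC)CC)Cc1c(OCC=C)cc(OC)c2c(=O)cc(-c3ccc(OCC=C)cc3OCC=C)oc12 | intermediate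
29 | 2-[2,4-bis(prop-2-en-1-yloxy)phenyl]-8-[(2R)-5-hydroxy-5-methyl-2-(prop-1-en-2-yl)hexyl]-5-methoxy-7-(prop-2-en-1-yloxy)-4H-chromen-4-one | C=C(C)[C@H](CCC(C)(C)O)Cc1c(OCC=C)cc(OC)c2c(=O)cc(-c3ccc(OCC=C)cc3OCC=C)oc12 | intermediate
30 | 2-(2,4-dihydroxyphenyl)-7-hydroxy-8-[(2R)-5-hydroxy-5-methyl-2-(prop-1-en-2-yl)hexyl]-5-methoxy-4H-chromen-4-one | C=C(C)[C@H](CCC(C)(C)O)Cc1c(O)cc(OC)c2c(=O)cc(-c3ccc(O)cc3O)oc12 | target

**Step count**
Total steps: 20. Longest linear sequence: 19 (steps 1–15 and 17–20, from 1); step 16 is a one-step side branch.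

**Three steps most likely to fail, with fallbacks**

Step 13 (late ortho-lithiation/acylation). The hindered aryllithium 20 may deprotonate N-methoxy-N-methylacetamide instead of adding to it, returning 19. The fallback sets out from 19 and returns at 21. Lithiate as before and trap 20 with acetaldehyde, which adds much faster than it enolises, to give the secondary benzylic alcohol 1-[6-methoxy-2,4-bis(methoxymethoxy)-3-{(2R)-5-methyl-2-(prop-1-en-2-yl)-5-[(triethylsilyl)oxy]hexyl}phenyl]ethan-1-ol F1 as a mixture of carbinol epimers. Oxidise this with Dess–Martin periodinane buffered with NaHCO3 in CH2Cl2 to ketone 21.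

Step 14 (acid-free removal of two MOM groups next to the acetyl group). The MOM ether wedged between the acetyl group and the side chain may exchange slowly, and the ketone may be silylated. The fallback sets out from 19 and returns at 23, so the acetal exchange is run before any ketone is present and the carbonyl is then brought in without organolithium chemistry. Treat 19 with Et3SiOTf/2,2′-bipyridyl to give the tris-silyl compound 5-methoxy-2-{(2R)-5-methyl-2-(prop-1-en-2-yl)-5-[(triethylsilyl)oxy]hexyl}-1,3-bis[(triethylsilyl)oxy]benzene F2. Methanolysis with K2CO3/MeOH gives the resorcinol 5-methoxy-2-{(2R)-5-methyl-2-(prop-1-en-2-yl)-5-[(triethylsilyl)oxy]hexyl}benzene-1,3-diol F3. Magnesium-phenoxide-directed ortho-formylation (MgCl2, Et3N, paraformaldehyde, MeCN, 70 °C; both open positions are equivalent) gives the salicylaldehyde 2,4-dihydroxy-6-methoxy-3-{(2R)-5-methyl-2-(prop-1-en-2-yl)-5-[(triethylsilyl)oxy]hexyl}benzaldehyde F4. Excess MeMgBr in THF at 0 °C gives the carbinol 1-[2,4-dihydroxy-6-methoxy-3-{(2R)-5-methyl-2-(prop-1-en-2-yl)-5-[(triethylsilyl)oxy]hexyl}phenyl]ethan-1-ol F5, which is oxidised crude with MnO2 in CH2Cl2 to 23.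

Step 17 (crossed Claisen condensation of a hindered enolate with an electron-rich benzoate). If C-acylation is sluggish, the two rings are joined by an aldol condensation instead and the oxidation level is adjusted afterwards; the fallback sets out from 24 and returns at 28. 2,4-Dihydroxybenzaldehyde is allylated (allyl bromide, K2CO3, DMF) to 2,4-bis(prop-2-en-1-yloxy)benzaldehyde F6. Claisen–Schmidt condensation of 24 with F6 (KOH, EtOH, rt) gives the chalcone (2E)-3-[2,4-bis(prop-2-en-1-yloxy)phenyl]-1-[2-hydroxy-6-methoxy-3-{(2R)-5-methyl-2-(prop-1-en-2-yl)-5-[(triethylsilyl)oxy]hexyl}-4-(prop-2-en-1-yloxy)phenyl]prop-2-en-1-one F7. Oxa-Michael ring closure (NaOAc, EtOH, reflux) gives the flavanone 2-[2,4-bis(prop-2-en-1-yloxy)phenyl]-5-methoxy-8-{(2R)-5-methyl-2-(prop-1-en-2-yl)-5-[(triethylsilyl)oxy]hexyl}-7-(prop-2-en-1-yloxy)-2,3-dihydro-4H-chromen-4-one F8 as a mixture of C-2 epimers. Dehydrogenation with DDQ in dioxane at reflux gives flavone 28.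

**Further compounds**
F1 | step 13 | 1-[6-methoxy-2,4-bis(methoxymethoxy)-3-{(2R)-5-methyl-2-(prop-1-en-2-yl)-5-[(triethylsilyl)oxy]hexyl}phenyl]ethan-1-ol | C=C(C)[C@H](CCC(C)(C)O[Si](CC)(CC)CC)Cc1c(OCOC)cc(OC)c(C(C)O)c1OCOC
F2 | step 14 | 5-methoxy-2-{(2R)-5-methyl-2-(prop-1-en-2-yl)-5-[(triethylsilyl)oxy]hexyl}-1,3-bis[(triethylsilyl)oxy]benzene | C=C(C)[C@H](CCC(C)(C)O[Si](CC)(CC)CC)Cc1c(O[Si](CC)(CC)CC)cc(OC)cc1O[Si](CC)(CC)CC
F3 | step 14 | 5-methoxy-2-{(2R)-5-methyl-2-(prop-1-en-2-yl)-5-[(triethylsilyl)oxy]hexyl}benzene-1,3-diol | C=C(C)[C@H](CCC(C)(C)O[Si](CC)(CC)CC)Cc1c(O)cc(OC)cc1O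
F4 | step 14 | 2,4-dihydroxy-6-methoxy-3-{(2R)-5-methyl-2-(prop-1-en-2-yl)-5-[(triethylsilyl)oxy]hexyl}benzaldehyde | C=C(C)[C@H](CCC(C)(C)O[Si](CC)(CC)CC)Cc1c(O)cc(OC)c(C=O)c1O
F5 | step 14 | 1-[2,4-dihydroxy-6-methoxy-3-{(2R)-5-methyl-2-(prop-1-en-2-yl)-5-[(triethylsilyl)oxy]hexyl}phenyl]ethan-1-ol | C=C(C)[C@H](CCC(C)(C)O[Si](CC)(CC)CC)Cc1c(O)cc(OC)c(C(C)O)c1O
F6 | step 17 | 2,4-bis(prop-2-en-1-yloxy)benzaldehyde | O=Cc1ccc(OCC=C)cc1OCC=C
F7 | step 17 | (2E)-3-[2,4-bis(prop-2-en-1-yloxy)phenyl]-1-[2-hydroxy-6-methoxy-3-{(2R)-5-methyl-2-(prop-1-en-2-yl)-5-[(triethylsilyl)oxy]hexyl}-4-(prop-2-en-1-yloxy)phenyl]prop-2-en-1-one | C=C(C)[C@H](CCC(C)(C)O[Si](CC)(CC)CC)Cc1c(OCC=C)cc(OC)c(C(=O)/C=C/c2ccc(OCC=C)cc2OCC=C)c1O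
F8 | step 17 | 2-[2,4-bis(prop-2-en-1-yloxy)phenyl]-5-methoxy-8-{(2R)-5-methyl-2-(prop-1-en-2-yl)-5-[(triethylsilyl)oxy]hexyl}-7-(prop-2-en-1-yloxy)-2,3-dihydro-4H-chromen-4-one (C-2 epimers) | C=C(C)[C@H](CCC(C)(C)O[Si](CC)(CC)CC)Cc1c(OCC=C)cc(OC)c2C(=O)CC(c3ccc(OCC=C)cc3OCC=C)Oc12
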